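**Plan**
- Retrosynthesis cuts the two malonate C15–O ester bonds, then C12–C13 (sp3–sp2 coupling), C11–C12 and C9–C11 (two one-carbon olefinations), the C8–O bond, the ring A bond C3–C4, and finally the C10–C1 and C10–CH3 bonds, which leads back to (R)-carvone.
- Forward, the carvone ring is ring B (C5–C10; its carbonyl is C9, its methyl is C17). Methylation and an acrolein aldol/oxidation place the C20 methyl and a C1–C3 acryloyl arm on C10, and hydrogen-atom transfer to the isopropenyl group closes ring A through C3–C4.
- C1 is then deoxygenated, C8 is hydroxylated, C11 and C12 are added one carbon at a time, C13–C16 arrive by B-alkyl Suzuki coupling, and two alcohols are joined through malonic acid.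
- Stereochemistry: C5 comes from (R)-carvone; C10 from aldol attack anti to the isopropenyl group; C8 from α-face Rubottom oxidation; C9 from α-face hydroboration; 13E from an (E)-enol triflate coupled with retention.
- Enabling feature: the gem-dimethyl carbon C4 of ring A is bonded to the ring-fusion carbon C5, so it is a hydrogenated isopropenyl group on the six-membered ring B, which is the substitution pattern of carvone.

Key step: step 4

Remark: the SMILES is read as the malonate diester of (13E)-labd-13-ene-8α,15-diol of the normal series (5S,8R,9R,10S). Bicyclic compounds carry labdane numbering, α is the face opposite the C10 methyl, and all of them have 5α-H and 10β-CH3.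

Step 1
Reactants: 1 (R)-(−)-carvone; 2 iodomethane
Product: 4 6-methylcarvone (C6 epimers; methyl mainly trans to isopropenyl), via carvone lithium dienolate 3 (not isolated)
Conditions: LiN(iPr)2, THF, −78 °C; MeI, −78 → 0 °C
Reagents that add atoms: iodomethane, CI
Why: Kinetic α′-deprotonation of the enone and C-alkylation of the cross-conjugated enolate (enolate alkylation) should install the future C20 methyl; the C6 configuration is of no consequence because step 2 passes through the planar enolate again.

Step 2
Reactants: 4 6-methylcarvone; 5 acrolein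
Product: 7 6-(1-hydroxyprop-2-enyl)-6-methylcarvone (hydroxyallyl anti to isopropenyl; carbinol epimers), via lithium enolate 6 (not isolated)
Conditions: LiN(iPr)2, THF, −78 °C; acrolein, −78 °C; AcOH quench at −78 °C
Reagents that add atoms: acrolein, C=CC=O
Why: The tetrasubstituted lithium enolate should undergo a directed aldol 1,2-addition to acrolein on the face anti to the neighbouring isopropenyl group, which sets the quaternary C10 with its methyl cis to isopropenyl (introducing the methyl first and the three-carbon arm second is what gives this relationship), and the cold acidic quench suppresses retro-aldol cleavage.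

Step 3
Reactants: 7 6-(1-hydroxyprop-2-enyl)-6-methylcarvone
Product: 8 6-acryloyl-6-methylcarvone (acryloyl anti to isopropenyl)
Conditions: Dess–Martin periodinane, NaHCO3, CH2Cl2, 0 °C → rt
Reagents that add atoms: none
Why: Dess–Martin oxidation of the secondary allylic alcohol should give the vinyl ketone under neutral buffered conditions that spare the non-enolisable 1,3-diketone, and it removes the carbinol stereocentre.

Step 4
Reactants: 8 6-acryloyl-6-methylcarvone
Product: 9 11-nordrim-7-ene-1,9-dione (trans-fused; 5α-H; 10β-CH3)
Conditions: Fe(acac)3 (0.3 equiv), PhSiH3 (2.5 equiv), EtOH/HOCH2CH2OH (5:1), 60 °C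
Reagents that add atoms: none
Why: Fe(acac)3 and PhSiH3 in ethanol should form an iron hydride that transfers a hydrogen atom to the CH2 terminus of the electron-rich 1,1-disubstituted isopropenyl group, creating the second methyl on C4 and a nucleophilic tertiary radical. This radical should add to the unsubstituted β-carbon C3 of the acryloyl group, a polarity-matched Giese addition that forms C3–C4 and closes ring A in the 6-endo-trig mode, whereas 5-exo attack at C2 would be polarity-mismatched and would join two fully substituted carbons. The resulting α-keto radical at C2 is expected to be reduced by divalent iron to the enolate and protonated by the solvent, which returns trivalent iron to the cycle. The closest known reaction type is the iron-hydride reductive olefin coupling (hydrogen-atom-transfer radical conjugate addition) in its intramolecular form. No stereocentre is created, since C4 becomes a gem-dimethyl carbon and the trans ring fusion is already fixed by C5 and C10, whose reacting arms sit trans-diequatorial on ring B. The step needs hydrogen-atom transfer to occur at the isopropenyl group only, which the much lower reactivity of the two electron-poor enone double bonds towards the metal hydride should secure, and the ring B enone cannot be reached by the C4 radical in a ring of workable size.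

Step 5
Reactants: 9 11-nordrim-7-ene-1,9-dione
Product: 11 9-oxo-11-nordrima-1,7-dien-1-yl trifluoromethanesulfonate, via potassium C1–C2 enolate 10 (not isolated)
Conditions: KN(SiMe3)2, THF, −78 °C; PhNTf2, −78 → 0 °C
Reagents that add atoms: N-phenylbis(trifluoromethanesulfonimide), FC(F)(F)S(=O)(=O)N(c1ccccc1)S(=O)(=O)C(F)(F)F
Why: C2 carries the only α-hydrogens of the dione (C10 is quaternary and the C9 enone could only be deprotonated at its γ-positions), so kinetic enolisation followed by O-sulfonylation (enol triflate formation) should single out the C1 carbonyl.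

Step 6
Reactants: 11 9-oxo-11-nordrima-1,7-dien-1-yl trifluoromethanesulfonate
Product: 12 11-nordrima-1,7-dien-9-one
Conditions: Pd(OAc)2 (5 mol %), PPh3, HCO2H, n-Bu3N, DMF, 60 °C
Reagents that add atoms: none
Why: Palladium-catalysed formate reduction of the enol triflate (oxidative addition to zerovalent palladium, decarboxylation of the formate ligand and C–H reductive elimination) should replace the C1 oxygen by hydrogen without touching the enone.

Step 7
Reactants: 12 11-nordrima-1,7-dien-9-one
Product: 13 11-nordriman-9-one (C8 epimers; equatorial 8α-CH3 drawn)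
Conditions: H2 (1 atm), palladium on carbon (Pd/C), EtOAc, rt
Reagents that add atoms: none
Why: Heterogeneous catalytic hydrogenation should saturate both the isolated C1=C2 and the conjugated C7=C8 double bonds while leaving the hindered ketone, and the C8 configuration need not be controlled because step 8 erases it.

Step 8
Reactants: 13 11-nordriman-9-one
Product: 14 9-(triethylsilyloxy)-11-nordrim-8-ene
Conditions: Et3SiOTf, Et3N, CH2Cl2, 0 °C → rt
Reagents that add atoms: triethylsilyl trifluoromethanesulfonate, CC[Si](CC)(CC)OS(=O)(=O)C(F)(F)F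
Why: Soft enolisation and O-silylation (silyl enol ether formation) can only proceed towards C8, the sole α-carbon bearing hydrogen, so a single tetrasubstituted enol ether should result from either C8 epimer.

Step 9
Reactants: 14 9-(triethylsilyloxy)-11-nordrim-8-ene
Product: 16 8α-(triethylsilyloxy)-11-nordriman-9-one (8β-CH3), via silyloxy epoxide 15 (not isolated)
Conditions: mCPBA, NaHCO3, CH2Cl2, −20 → 0 °C
Reagents that add atoms: meta-chloroperoxybenzoic acid, OOC(=O)c1cccc(Cl)c1
Why: In this Rubottom oxidation the peracid should epoxidise the electron-rich enol ether on the α-face, anti to the axial 10β-methyl, and ring opening with 1,4-silyl shift then gives the α-silyloxy ketone, which sets C8 (oxygen α, methyl β) and leaves the tertiary alcohol protected.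

Step 10
Reactants: 16 8α-(triethylsilyloxy)-11-nordriman-9-one; 17 methyltriphenylphosphonium bromide
Product: 18 8α-(triethylsilyloxy)drim-9(11)-ene
Conditions: Ph3PCH3Br, KOtBu, toluene, 100 °C
Reagents that add atoms: methyltriphenylphosphonium bromide, C[P+](c1ccccc1)(c1ccccc1)c1ccccc1.[Br-]
Why: Wittig methylenation with the alkoxide-generated ylide at elevated temperature is the established protocol for sterically shielded ketones, and because this ketone has no α-hydrogen it cannot be diverted by enolisation.

Step 11
Reactants: 18 8α-(triethylsilyloxy)drim-9(11)-ene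
Product: 20 8α-(triethylsilyloxy)driman-11-ol (9α-H), via alkylborane 19 (not isolated)
Conditions: BH3·SMe2, THF, 0 °C → rt; then NaOH, H2O2, 0 °C → rt
Reagents that add atoms: hydrogen peroxide, OO
Why: Hydroboration–oxidation places boron on the terminal C11 and should deliver hydrogen to C9 from the α-face, because the β-face is covered by the axial methyl groups on C8 and C10, which sets C9 with an equatorial β-CH2OH.

Step 12
Reactants: 20 8α-(triethylsilyloxy)driman-11-ol
Product: 21 8α-(triethylsilyloxy)driman-11-al
Conditions: Dess–Martin periodinane, NaHCO3, CH2Cl2, 0 °C → rt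
Reagents that add atoms: none
Why: Dess–Martin oxidation of the hindered primary alcohol should stop at the aldehyde under buffered conditions, and the equatorial formyl group is already the more stable C9 epimer.

Step 13
Reactants: 21 8α-(triethylsilyloxy)driman-11-al; 17 methyltriphenylphosphonium bromide
Product: 22 8α-(triethylsilyloxy)-13,14,15,16-tetranorlabd-11-ene
Conditions: Ph3PCH3Br, KOtBu, THF, 0 °C → rt
Reagents that add atoms: methyltriphenylphosphonium bromide, C[P+](c1ccccc1)(c1ccccc1)c1ccccc1.[Br-]
Why: Wittig methylenation of the aldehyde adds C12 as a terminal vinyl group, and the silyl ether on O8 blocks the retro-aldol pathway that a free β-alkoxide would open.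

Step 14
Reactants: 23 ethyl acetoacetate
Product: 24 ethyl (E)-3-(trifluoromethylsulfonyloxy)but-2-enoate
Conditions: Tf2O, aq. Me4NOH, hexanes, 5 °C
Reagents that add atoms: trifluoromethanesulfonic anhydride, FC(F)(F)S(=O)(=O)OS(=O)(=O)C(F)(F)F
Why: O-Triflation of the β-keto ester enolate with a non-chelating ammonium counter-ion (stereoselective enol triflate formation) should favour the (E)-isomer with the triflate trans to the ester, and this geometry later becomes 13E.

Step 15
Reactants: 22 8α-(triethylsilyloxy)-13,14,15,16-tetranorlabd-11-ene; 24 ethyl (E)-3-(trifluoromethylsulfonyloxy)but-2-enoate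
Product: 26 ethyl (13E)-8α-(triethylsilyloxy)labd-13-en-15-oate, via B-alkyl-9-BBN borane 25 (not isolated)
Conditions: 9-BBN, THF, rt → 50 °C; then 24, Pd(dppf)Cl2 (5 mol %), aq. K3PO4, THF/DMF, 50 °C
Reagents that add atoms: ethyl (E)-3-(trifluoromethylsulfonyloxy)but-2-enoate, CCOC(=O)/C=C(\C)OS(=O)(=O)C(F)(F)F
Why: Anti-Markovnikov hydroboration of the terminal vinyl group followed by B-alkyl Suzuki–Miyaura coupling should form C12–C13 with retention of the enol triflate geometry, so the trisubstituted alkene is obtained as the 13E isomer.

Step 16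
Reactants: 26 ethyl (13E)-8α-(triethylsilyloxy)labd-13-en-15-oate
Product: 27 (13E)-8α-(triethylsilyloxy)labd-13-en-15-ol
Conditions: iBu2AlH, CH2Cl2, −78 → 0 °C; aq. KNaC4H4O6 work-up
Reagents that add atoms: none
Why: Hydride reduction of the α,β-unsaturated ester with iBu2AlH proceeds by 1,2-addition and should give the allylic alcohol without touching the alkene geometry or the silyl ether.

Step 17
Reactants: 27 (13E)-8α-(triethylsilyloxy)labd-13-en-15-ol
Product: 28 (13E)-labd-13-ene-8α,15-diol
Conditions: Bu4NF, THF, rt → 50 °C
Reagents that add atoms: none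
Why: Fluoride-mediated desilylation should free the tertiary alcohol under non-acidic conditions, which avoids acid-induced cyclisation of the 8-hydroxyl onto the 13-alkene.

Step 18
Reactants: 28 (13E)-labd-13-ene-8α,15-diol (2 equiv); 29 malonic acid
Product: 30 bis[(13E)-8α-hydroxylabd-13-en-15-yl] propanedioate (CNP0254645.1)
Conditions: malonic acid (0.5 equiv), DCC, DMAP (cat.), CH2Cl2, 0 °C → rt
Reagents that add atoms: malonic acid, OC(=O)CC(=O)O
Why: Steglich esterification should acylate only the primary allylic hydroxyl of each diol, since the tertiary 8α-hydroxyl flanked by C9 and the axial methyl is too hindered to react, and this joins the two halves through the malonate.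

**Compound list**
1 | (R)-(−)-carvone | CC1=CC[C@H](CC1=O)C(C)=C | starting material
2 | iodomethane | CI | starting material
3 | carvone lithium dienolate | [Li+].[O-]C1=C[C@H](C(C)=C)CC=C1C | intermediate
4 | 6-methylcarvone (C6 epimers; trans epimer drawn) | O=C1[C@@H](C)[C@H](C(C)=C)CC=C1C | intermediate
5 | acrolein | C=CC=O | starting material
6 | lithium enolate of 6-methylcarvone | [Li+].[O-]C1=C(C)[C@H](C(C)=C)CC=C1C | intermediate
7 | 6-(1-hydroxyprop-2-enyl)-6-methylcarvone (hydroxyallyl anti to isopropenyl; carbinol epimers) | O=C1[C@@](C)(C(O)C=C)[C@H](C(C)=C)CC=C1C | intermediate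
8 | 6-acryloyl-6-methylcarvone (acryloyl anti to isopropenyl) | O=C1[C@@](C)(C(=O)C=C)[C@H](C(C)=C)CC=C1C | intermediate
9 | 11-nordrim-7-ene-1,9-dione (trans-fused; 5α-H; 10β-CH3) | O=C1[C@@]2(C)C(=O)CCC(C)(C)[C@@H]2CC=C1C | intermediate
10 | potassium C1–C2 enolate of 9 | O=C1[C@@]2(C)C([O-])=CCC(C)(C)[C@@H]2CC=C1C.[K+] | intermediate
11 | 9-oxo-11-nordrima-1,7-dien-1-yl trifluoromethanesulfonate | O=C1[C@@]2(C)C(OS(=O)(=O)C(F)(F)F)=CCC(C)(C)[C@@H]2CC=C1C | intermediate
12 | 11-nordrima-1,7-dien-9-one | O=C1[C@@]2(C)C=CCC(C)(C)[C@@H]2CC=C1C | intermediate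
13 | 11-nordriman-9-one (C8 epimers; equatorial 8α-CH3 drawn) | O=C1[C@@]2(C)CCCC(C)(C)[C@@H]2CC[C@H]1C | intermediate
14 | 9-(triethylsilyloxy)-11-nordrim-8-ene | CC[Si](CC)(CC)OC1=C(C)CC[C@H]2C(C)(C)CCC[C@]12C | intermediate
15 | 8α,9α-epoxy-9β-(triethylsilyloxy)-11-nordrimane (silyloxy epoxide) | CC[Si](CC)(CC)O[C@@]12O[C@]1(C)CC[C@H]3C(C)(C)CCC[C@]23C | intermediate
16 | 8α-(triethylsilyloxy)-11-nordriman-9-one (8β-CH3) | O=C1[C@@]2(C)CCCC(C)(C)[C@@H]2CC[C@@]1(C)O[Si](CC)(CC)CC | intermediate
17 | methyltriphenylphosphonium bromide | C[P+](c1ccccc1)(c1ccccc1)c1ccccc1.[Br-] | starting material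
18 | 8α-(triethylsilyloxy)drim-9(11)-ene | C=C1[C@@]2(C)CCCC(C)(C)[C@@H]2CC[C@@]1(C)O[Si](CC)(CC)CC | intermediate
19 | [8α-(triethylsilyloxy)driman-11-yl]borane (alkylborane; 9α-H) | BC[C@@H]1[C@@]2(C)CCCC(C)(C)[C@@H]2CC[C@@]1(C)O[Si](CC)(CC)CC | intermediate
20 | 8α-(triethylsilyloxy)driman-11-ol (9α-H) | OC[C@@H]1[C@@]2(C)CCCC(C)(C)[C@@H]2CC[C@@]1(C)O[Si](CC)(CC)CC | intermediate
21 | 8α-(triethylsilyloxy)driman-11-al | O=C[C@@H]1[C@@]2(C)CCCC(C)(C)[C@@H]2CC[C@@]1(C)O[Si](CC)(CC)CC | intermediate
22 | 8α-(triethylsilyloxy)-13,14,15,16-tetranorlabd-11-ene | C=C[C@@H]1[C@@]2(C)CCCC(C)(C)[C@@H]2CC[C@@]1(C)O[Si](CC)(CC)CC | intermediate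
23 | ethyl acetoacetate | CCOC(=O)CC(C)=O | starting material
24 | ethyl (E)-3-(trifluoromethylsulfonyloxy)but-2-enoate | CCOC(=O)/C=C(\C)OS(=O)(=O)C(F)(F)F | intermediate
25 | 12-(9-borabicyclo[3.3.1]nonan-9-yl)-8α-(triethylsilyloxy)-13,14,15,16-tetranorlabdane (B-alkyl-9-BBN borane) | B1(CC[C@@H]3[C@@]4(C)CCCC(C)(C)[C@@H]4CC[C@@]3(C)O[Si](CC)(CC)CC)C2CCCC1CCC2 | intermediate
26 | ethyl (13E)-8α-(triethylsilyloxy)labd-13-en-15-oate | CCOC(=O)/C=C(\C)CC[C@@H]1[C@@]2(C)CCCC(C)(C)[C@@H]2CC[C@@]1(C)O[Si](CC)(CC)CC | intermediate
27 | (13E)-8α-(triethylsilyloxy)labd-13-en-15-ol | C/C(=C\CO)CC[C@@H]1[C@@]2(C)CCCC(C)(C)[C@@H]2CC[C@@]1(C)O[Si](CC)(CC)CC | intermediate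
28 | (13E)-labd-13-ene-8α,15-diol | C/C(=C\CO)CC[C@@H]1[C@@]2(C)CCCC(C)(C)[C@@H]2CC[C@@]1(C)O | intermediate
29 | malonic acid | OC(=O)CC(=O)O | starting material
30 | bis[(13E)-8α-hydroxylabd-13-en-15-yl] propanedioate (CNP0254645.1) | C/C(=C\COC(=O)CC(=O)OC/C=C(\C)CC[C@@H]1[C@@]2(C)CCCC(C)(C)[C@@H]2CC[C@@]1(C)O)CC[C@@H]1[C@@]2(C)CCCC(C)(C)[C@@H]2CC[C@@]1(C)O | target

**Step count**
Total: 18 steps. Longest linear sequence: 17 steps (steps 1–13 and 15–18); step 14 is a one-step side branch.

**Steps most likely to fail**

Step 10. The ylide may fail to add to a carbonyl that is shielded on both sides by fully substituted carbons, so that the ketone is recovered or the silyl ether is lost on prolonged heating. The fallback replaces direct olefination by addition and elimination. It sets out from 16: CH3Li with CeCl3 in THF at −78 °C should add from the open α-face to give the tertiary carbinol 9α-methyl-8α-(triethylsilyloxy)-11-nordriman-9β-ol F1. Dehydration of F1 with the Burgess reagent in toluene at 70 °C can only remove a hydrogen from the new methyl group, since C8 and C10 carry none, and the route is rejoined at 18.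

Step 4. Before hydrogen-atom transfer takes place, ethanol may add in conjugate fashion to the doubly activated vinyl ketone, the vinyl ketone may oligomerise, or the non-enolisable 1,3-diketone may be cleaved by retro-Claisen attack; the tertiary radical may also be reduced before it cyclises. The fallback keeps the same C3–C4 closure but moves the activating group to C2 as a sulfone, which leaves no oxygen on C1. It sets out from 4: the lithium enolate (LiN(iPr)2, THF, −78 °C) is alkylated anti to the isopropenyl group with 3-bromo-2-(phenylsulfonyl)prop-1-ene to give 6-methyl-6-[2-(phenylsulfonyl)prop-2-enyl]carvone F2. Fe(acac)3 and PhSiH3 in ethanol at 60 °C should then close ring A at the CH2 terminus of the vinyl sulfone to give 2-(phenylsulfonyl)-11-nordrim-7-en-9-one F3. Lithium in liquid ammonia/THF at −78 °C, followed by NH4Cl, cleaves the C–S bond and reduces the enone in one operation, and the route is rejoined at 13 (steps 2–7 are bypassed).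

Step 2. Conjugate addition to acrolein and its anionic oligomerisation may outrun 1,2-addition at the congested tetrasubstituted enolate carbon, leaving 4 unreacted. The fallback uses a saturated aldehyde in which the vinyl group is latent. It sets out from 4: the same lithium enolate is combined at −78 °C with 3-(phenylselanyl)propanal to give 6-[1-hydroxy-3-(phenylselanyl)propyl]-6-methylcarvone F4. Oxidation with H2O2 and pyridine in CH2Cl2 at 0 °C → rt gives the selenoxide of this aldol F5, whose syn-elimination at room temperature unveils the terminal alkene, and the route is rejoined at 7.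

**Further compounds**
F1 | step 10 | 9α-methyl-8α-(triethylsilyloxy)-11-nordriman-9β-ol | C[C@@]1(O)[C@@]2(C)CCCC(C)(C)[C@@H]2CC[C@@]1(C)O[Si](CC)(CC)CC
F2 | step 4 | 6-methyl-6-[2-(phenylsulfonyl)prop-2-enyl]carvone (sulfonylallyl anti to isopropenyl) | O=C1[C@@](C)(CC(=C)S(=O)(=O)c2ccccc2)[C@H](C(C)=C)CC=C1C
F3 | step 4 | 2-(phenylsulfonyl)-11-nordrim-7-en-9-one (C2 epimers) | O=C1[C@@]2(C)CC(CC(C)(C)[C@@H]2CC=C1C)S(=O)(=O)c1ccccc1
F4 | step 2 | 6-[1-hydroxy-3-(phenylselanyl)propyl]-6-methylcarvone (carbinol epimers) | O=C1[C@@](C)(C(O)CC[Se]c2ccccc2)[C@H](C(C)=C)CC=C1C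
F5 | step 2 | selenoxide of F4 | O=C1[C@@](C)(C(O)CC[Se](=O)c2ccccc2)[C@H](C(C)=C)CC=C1C
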